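**Strategy.** The ten-membered carbocycle is opened at C3–C4. The feature used is that C3 is the allylic carbon of the E-configured C1=C2 double bond, while its ring neighbour C4 carries the isopropyl group and is α to the oxygen-bearing C5. With C5 as a ketone and a phenylsulfonyl group on C4, C4 becomes a soft carbanion and C1–C3 a π-allyl electrophile. One palladium-catalysed allylic alkylation then forms C3–C4 and closes the ring without added base. The precursor is an open-chain, farnesane-type C3 methyl carbonate bearing the C4 keto sulfone and a C7 triethylsilyl ether. Its only stereocentre comes from (R)-mevalonolactone. Sulfinate loss later sets the 3Z alkene, and the C7 hydroxyl directs reduction at C5.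

Key step: step 13

Assumption: ring atoms are labelled C1 (methyl-bearing alkene carbon), C2, C3, C4 (isopropyl), C5 (acyloxy), C6, C7 (carbinol) and C8–C10. Open-chain intermediates keep these labels, ring names use them as locants, and the target is then (1E,3Z,5S,7S).

Step 1
Reactants: 1 sodium benzenesulfinate; 2 1-bromo-2-methylpropane
Product: 3 isobutyl phenyl sulfone
Conditions: n-Bu4NI (10 mol %), DMF, 80 °C
Reagents that add atoms: none
Why: SN2 alkylation of the ambident sulfinate at sulfur by a primary bromide, with iodide catalysis to offset the β-branching, is the standard sulfone synthesis and should give the sulfone rather than the sulfinate ester.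

Step 2
Reactants: 4 but-2-yn-1-ol
Product: 7 (E)-3-iodobut-2-en-1-ol, via aluminium alkoxide 5 (not isolated), via alkenylzirconocene 6 (not isolated)
Conditions: i-Bu2AlH (1.0 equiv), THF, 0 °C; Cp2ZrHCl (1.3 equiv), 23 °C; I2, −78 → 0 °C; 1 M HCl
Reagents that add atoms: iodine, I-I
Why: Hydrozirconation–iodinolysis: once the hydroxyl is masked as a bulky aluminium alkoxide, Cp2ZrHCl adds syn across the alkyne with zirconium at the less hindered methyl-bearing carbon, and iodine replaces zirconium with retention, so the E geometry of the later C1=C2 bond is fixed here.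

Step 3
Reactants: 8 4-hydroxybenzoic acid
Product: 10 4-(tert-butyldimethylsilyloxy)benzoic acid, via bis-silylated acid 9 (not isolated)
Conditions: t-BuMe2SiCl (2.3 equiv), imidazole (5 equiv), DMF, 23 °C; then AcOH/THF/H2O, 23 °C
Reagents that add atoms: tert-butyldimethylsilyl chloride, CC(C)(C)[Si](C)(C)Cl
Why: Exhaustive silylation followed by mild hydrolysis relies on the much higher lability of a silyl ester than of an aryl silyl ether, leaving the phenol masked by a group that fluoride removes without touching a benzoate ester.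

Step 4
Reactants: 11 (R)-mevalonolactone
Product: 12 (R)-3,5-dihydroxy-N-methoxy-N,3-dimethylpentanamide
Conditions: MeNH(OMe)·HCl (3 equiv), AlMe3 (3 equiv), CH2Cl2, 0 → 23 °C; aq. potassium sodium tartrate; used crude
Reagents that add atoms: N,O-dimethylhydroxylamine hydrochloride, CNOC.Cl
Why: Weinreb aminolysis of the lactone by the aluminium amide differentiates the two arms at the untouched carbinol centre (future C7), the amide carbon being the future C9 and the CH2OH carbon the future C5, which is the assignment that turns the R lactone into the 7S series.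

Step 5
Reactants: 12 (R)-3,5-dihydroxy-N-methoxy-N,3-dimethylpentanamide
Product: 13 (R)-N-methoxy-N,3-dimethyl-3,5-bis(triethylsilyloxy)pentanamide
Conditions: Et3SiOTf (2.5 equiv), 2,6-lutidine (4 equiv), CH2Cl2, −78 → 0 °C
Reagents that add atoms: triethylsilyl trifluoromethanesulfonate, CC[Si](CC)(CC)OS(=O)(=O)C(F)(F)F
Why: Silyl triflate with a hindered pyridine base silylates the primary and the tertiary hydroxyl alike, which stops relactonisation, blocks later retro-aldol cleavage at C6–C7 and leaves a tertiary ether that mild fluoride can still remove.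

Step 6
Reactants: 13 (R)-N-methoxy-N,3-dimethyl-3,5-bis(triethylsilyloxy)pentanamide
Product: 14 (R)-3-methyl-3,5-bis(triethylsilyloxy)pentanal
Conditions: i-Bu2AlH (1.3 equiv), THF, −78 °C; aq. potassium sodium tartrate
Reagents that add atoms: none
Why: Partial reduction of a Weinreb amide by i-Bu2AlH at low temperature stops at the aldehyde, so the two arms stay different and the centre stays intact.

Step 7
Reactants: 14 (R)-3-methyl-3,5-bis(triethylsilyloxy)pentanal
Product: 15 (S)-4-methyl-4,6-bis(triethylsilyloxy)hex-1-ene
Conditions: Ph3PCH3Br (1.5 equiv), KN(SiMe3)2 (1.4 equiv), THF, 0 °C; then 14, −78 → 0 °C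
Reagents that add atoms: methyltriphenylphosphonium bromide, C[P+](c1ccccc1)(c1ccccc1)c1ccccc1.[Br-]
Why: Wittig methylenation with a non-stabilised ylide is faster than enolisation of the β-silyloxy aldehyde at low temperature and adds C10 (the descriptor changes only because the substituent ranking changes).

Step 8
Reactants: 15 (S)-4-methyl-4,6-bis(triethylsilyloxy)hex-1-ene; 7 (E)-3-iodobut-2-en-1-ol
Product: 17 (2E,7S)-3,7-dimethyl-7,9-bis(triethylsilyloxy)non-2-en-1-ol, via B-alkyl-9-BBN 16 (not isolated)
Conditions: 9-BBN-H (1.3 equiv), THF, 23 °C; H2O; then 7, PdCl2(dppf) (5 mol %), AsPh3 (5 mol %), Cs2CO3 (2 equiv), DMF, 23 °C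
Reagents that add atoms: none
Why: Anti-Markovnikov hydroboration of the only alkene puts boron on C10, and the B-alkyl Suzuki–Miyaura coupling then forms C10–C1 with retention of the iodoalkene geometry, which delivers the E trisubstituted C1=C2 alkene convergently.

Step 9
Reactants: 17 (2E,7S)-3,7-dimethyl-7,9-bis(triethylsilyloxy)non-2-en-1-ol
Product: 18 (2E,7S)-3,7-dimethyl-7,9-bis(triethylsilyloxy)non-2-en-1-yl methyl carbonate
Conditions: ClCO2Me (1.5 equiv), pyridine (3 equiv), CH2Cl2, 0 °C
Reagents that add atoms: methyl chloroformate, COC(=O)Cl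
Why: Acylation of the only free hydroxyl by a chloroformate gives the allylic carbonate, the leaving group that later supplies its own base.

Step 10
Reactants: 18 (2E,7S)-3,7-dimethyl-7,9-bis(triethylsilyloxy)non-2-en-1-yl methyl carbonate
Product: 20 (2E,7S)-3,7-dimethyl-9-oxo-7-(triethylsilyloxy)non-2-en-1-yl methyl carbonate, via alkoxysulfonium chloride 19 (not isolated)
Conditions: (COCl)2 (4 equiv), DMSO (8 equiv), CH2Cl2, −78 → −35 °C; Et3N (16 equiv), −78 → 0 °C
Reagents that add atoms: none
Why: Swern oxidation applied directly to a silyl ether: the chlorosulfonium salt attacks only the unhindered primary C5 oxygen, chlorotriethylsilane leaves, and base collapses the alkoxysulfonium salt to the aldehyde while the crowded tertiary C7 ether and the carbonate are untouched.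

Step 11
Reactants: 20 (2E,7S)-3,7-dimethyl-9-oxo-7-(triethylsilyloxy)non-2-en-1-yl methyl carbonate; 3 isobutyl phenyl sulfone
Product: 22 C5 hydroxy C4 sulfone (mixture of C4 and C5 epimers), via lithiated sulfone 21 (not isolated)
Conditions: 3 (1.15 equiv), n-BuLi (1.1 equiv), THF, −78 °C; then 20, −78 °C; AcOH quench at −78 °C
Reagents that add atoms: none
Why: Addition of an α-lithio sulfone to an aldehyde (the first stage of a Julia olefination) is far faster at −78 °C than attack on the carbonate and needs one equivalent of carbanion, whereas acylation by a C5 ester would need two and would endanger the carbonate; the cold quench prevents silyl migration, and the C4 and C5 centres form without control and are erased in steps 12 to 14.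

Step 12
Reactants: 22 C5 hydroxy C4 sulfone
Product: 23 open-chain keto sulfone carbonate (7S; C4 labile)
Conditions: Dess–Martin periodinane (1.5 equiv), CH2Cl2, 0 → 23 °C
Reagents that add atoms: none
Why: Dess–Martin oxidation works under nearly neutral conditions, so the β-silyloxy ketone does not eliminate, the carbonate survives and the configurationally labile C4–H keto sulfone is obtained.

Step 13
Reactants: 23 open-chain keto sulfone carbonate
Product: 25 ten-membered keto sulfone (both C4 epimers), via π-allylpalladium zwitterion 24 (not isolated)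
Conditions: Pd(PPh3)4 (10 mol %), Ph2PCH2CH2PPh2 (10 mol %), THF, 65 °C, 23 added by syringe pump over 12 h (final 2 mM)
Reagents that add atoms: none
Why: Zerovalent palladium ionises the C3 carbonate to a cationic π-allyl complex of divalent palladium spanning C1–C3, and the expelled methyl carbonate ion loses CO2 to give methoxide, which removes the acidic C4 proton, so zwitterion 24 arises without external base. The stabilised carbanion attacks the allyl ligand on the face opposite the metal, which is the Tsuji–Trost allylic alkylation in the macrocyclising form established for sulfonyl-stabilised carbanions. Bond formation at the unsubstituted terminus C3 closes the ten-membered carbocycle in the endo mode (all three allyl carbons end up in the ring), whereas attack at C1 would be an eight-membered exo closure joining two fully substituted carbons. C4 becomes a stereocentre without control, which is harmless because both epimers lose it in step 14, and C7 is a spectator. The step needs C- rather than O-allylation, attack at C3 and retention of the E geometry: an O-allyl enol ether should re-ionise under the catalyst and drain to the ketone, the bulk of the isopropyl-bearing carbanion and of C1 directs attack to C3, and syn/anti exchange at C1 would require a σ-bond from palladium to a tertiary carbon. Slow addition at high dilution holds back dimerisation.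

Step 14
Reactants: 25 ten-membered keto sulfone
Product: 26 (1E,3Z,7S)-4-isopropyl-1,7-dimethyl-7-(triethylsilyloxy)cyclodeca-1,3-dien-5-one
Conditions: DBU (3 equiv), toluene, 23 → 60 °C
Reagents that add atoms: none
Why: Dehydrosulfonylation (1,2-elimination of benzenesulfinic acid from a crowded tertiary α-sulfonyl ketone): the amidine removes an allylic C3 hydrogen antiperiplanar to the C4–S bond to give the fully conjugated dienone, a non-ionic base being chosen because an alkoxide would enolise C6 and expel the C7 silyloxy group, and the in-ring cis (3Z) geometry is expected because an E,E-1,3-diene is more strained in a ten-membered ring and reversible sulfinate addition lets the isomers equilibrate.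

Step 15
Reactants: 26 (1E,3Z,7S)-4-isopropyl-1,7-dimethyl-7-(triethylsilyloxy)cyclodeca-1,3-dien-5-one
Product: 27 (1E,3Z,7S)-7-hydroxy-4-isopropyl-1,7-dimethylcyclodeca-1,3-dien-5-one
Conditions: HF·pyridine, pyridine, THF, 0 → 23 °C
Reagents that add atoms: none
Why: Fluoride desilylation in a buffered, slightly acidic medium frees the tertiary hydroxyl without ever forming the C7 alkoxide, so retro-aldol ring opening of the β-hydroxy ketone is avoided.

Step 16
Reactants: 27 (1E,3Z,7S)-7-hydroxy-4-isopropyl-1,7-dimethylcyclodeca-1,3-dien-5-one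
Product: 29 (1E,3Z,5S,7S)-4-isopropyl-1,7-dimethylcyclodeca-1,3-diene-5,7-diol, via diethylboron chelate 28 (not isolated)
Conditions: Et2BOMe (1.3 equiv), THF/MeOH 4:1, 23 °C, 1 h, then −78 °C; NaBH4 (1.5 equiv), −78 °C; AcOH; repeated MeOH azeotrope
Reagents that add atoms: none
Why: Narasaka–Prasad reduction: the C7 oxygen binds the Et2B group, boron chelates the C5 carbonyl in a six-membered half-chair, and external hydride adds axially in 1,2 fashion so that C5–O ends up syn to C7–O with the ring bonds to C4 and C8 both equatorial on the chelate, which corresponds to 5S.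

Step 17
Reactants: 29 (1E,3Z,5S,7S)-4-isopropyl-1,7-dimethylcyclodeca-1,3-diene-5,7-diol; 10 4-(tert-butyldimethylsilyloxy)benzoic acid
Product: 30 C5 4-(tert-butyldimethylsilyloxy)benzoate of diol 29
Conditions: 10 (1.3 equiv), EDC·HCl (1.5 equiv), 4-(dimethylamino)pyridine (0.5 equiv), CH2Cl2, 0 → 23 °C
Reagents that add atoms: none
Why: Steglich esterification acylates the secondary allylic C5 hydroxyl while the tertiary C7 hydroxyl is too hindered to react, and C5 keeps its configuration because its C–O bond is not broken.

Step 18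
Reactants: 30 C5 4-(tert-butyldimethylsilyloxy)benzoate of diol 29
Product: 31 (1E,3Z,5S,7S)-7-hydroxy-4-isopropyl-1,7-dimethylcyclodeca-1,3-dien-5-yl 4-hydroxybenzoate (CNP0130127.1)
Conditions: n-Bu4NF (1.1 equiv), AcOH (1.1 equiv), THF, 0 °C
Reagents that add atoms: none
Why: Fluoride cleaves the aryl silyl ether quickly and acetic acid buffers the phenoxide, so the allylic benzoate, the tertiary alcohol and the diene are left alone.

**Compound list**

1 | sodium benzenesulfinate | [Na+].[O-]S(=O)c1ccccc1 | starting material
2 | 1-bromo-2-methylpropane | CC(C)CBr | starting material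
3 | isobutyl phenyl sulfone | CC(C)CS(=O)(=O)c1ccccc1 | intermediate
4 | but-2-yn-1-ol | CC#CCO | starting material
5 | diisobutylaluminium but-2-yn-1-olate (not isolated) | CC#CCO[Al](CC(C)C)CC(C)C | intermediate
6 | (E)-alkenylzirconocene chloride, Zr on the methyl-bearing carbon and trans to CH2O, cyclopentadienyl rings drawn σ-bonded (not isolated) | C/C(=C\CO[Al](CC(C)C)CC(C)C)[Zr](Cl)(C1C=CC=C1)C1C=CC=C1 | intermediate
7 | (E)-3-iodobut-2-en-1-ol | I/C(C)=C/CO | intermediate
8 | 4-hydroxybenzoic acid | OC(=O)c1ccc(O)cc1 | starting material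
9 | tert-butyldimethylsilyl 4-(tert-butyldimethylsilyloxy)benzoate (not isolated) | CC(C)(C)[Si](C)(C)OC(=O)c1ccc(O[Si](C)(C)C(C)(C)C)cc1 | intermediate
10 | 4-(tert-butyldimethylsilyloxy)benzoic acid | OC(=O)c1ccc(O[Si](C)(C)C(C)(C)C)cc1 | intermediate
11 | (R)-mevalonolactone | C[C@@]1(O)CCOC(=O)C1 | starting material
12 | (R)-3,5-dihydroxy-N-methoxy-N,3-dimethylpentanamide | OCC[C@@](C)(O)CC(=O)N(C)OC | intermediate
13 | (R)-N-methoxy-N,3-dimethyl-3,5-bis(triethylsilyloxy)pentanamide | CC[Si](CC)(CC)OCC[C@@](C)(O[Si](CC)(CC)CC)CC(=O)N(C)OC | intermediate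
14 | (R)-3-methyl-3,5-bis(triethylsilyloxy)pentanal | CC[Si](CC)(CC)OCC[C@@](C)(O[Si](CC)(CC)CC)CC=O | intermediate
15 | (S)-4-methyl-4,6-bis(triethylsilyloxy)hex-1-ene | CC[Si](CC)(CC)OCC[C@@](C)(O[Si](CC)(CC)CC)CC=C | intermediate
16 | 9-[(S)-4-methyl-4,6-bis(triethylsilyloxy)hexyl]-9-borabicyclo[3.3.1]nonane (not isolated) | CC[Si](CC)(CC)OCC[C@@](C)(O[Si](CC)(CC)CC)CCCB1C2CCCC1CCC2 | intermediate
17 | (2E,7S)-3,7-dimethyl-7,9-bis(triethylsilyloxy)non-2-en-1-ol | CC[Si](CC)(CC)OCC[C@@](C)(O[Si](CC)(CC)CC)CCC/C(C)=C/CO | intermediate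
18 | (2E,7S)-3,7-dimethyl-7,9-bis(triethylsilyloxy)non-2-en-1-yl methyl carbonate | CC[Si](CC)(CC)OCC[C@@](C)(O[Si](CC)(CC)CC)CCC/C(C)=C/COC(=O)OC | intermediate
19 | dimethyl(alkoxy)sulfonium chloride on the C5 oxygen (not isolated) | C[S+](C)OCC[C@@](C)(O[Si](CC)(CC)CC)CCC/C(C)=C/COC(=O)OC.[Cl-] | intermediate
20 | (2E,7S)-3,7-dimethyl-9-oxo-7-(triethylsilyloxy)non-2-en-1-yl methyl carbonate | O=CC[C@@](C)(O[Si](CC)(CC)CC)CCC/C(C)=C/COC(=O)OC | intermediate
21 | α-lithio isobutyl phenyl sulfone (not isolated) | [Li]C(C(C)C)S(=O)(=O)c1ccccc1 | intermediate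
22 | (2E,7S)-9-hydroxy-3,7,11-trimethyl-10-(phenylsulfonyl)-7-(triethylsilyloxy)dodec-2-en-1-yl methyl carbonate, epimers at route C4 and C5 | CC(C)C(C(O)C[C@@](C)(O[Si](CC)(CC)CC)CCC/C(C)=C/COC(=O)OC)S(=O)(=O)c1ccccc1 | intermediate
23 | (2E,7S)-3,7,11-trimethyl-9-oxo-10-(phenylsulfonyl)-7-(triethylsilyloxy)dodec-2-en-1-yl methyl carbonate, route C4 labile | CC(C)C(C(=O)C[C@@](C)(O[Si](CC)(CC)CC)CCC/C(C)=C/COC(=O)OC)S(=O)(=O)c1ccccc1 | intermediate
24 | π-allylpalladium cation with C4 keto sulfone carbanion, drawn as the σ-allyl form without phosphines (not isolated) | CC(C)[C-](C(=O)C[C@@](C)(O[Si](CC)(CC)CC)CCC/C(C)=C/C[Pd+])S(=O)(=O)c1ccccc1 | intermediate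
25 | (1E,7S)-4-isopropyl-1,7-dimethyl-4-(phenylsulfonyl)-7-(triethylsilyloxy)cyclodec-1-en-5-one, C4 epimers | C/C1=C\CC(C(C)C)(S(=O)(=O)c2ccccc2)C(=O)C[C@@](C)(O[Si](CC)(CC)CC)CCC1 | intermediate
26 | (1E,3Z,7S)-4-isopropyl-1,7-dimethyl-7-(triethylsilyloxy)cyclodeca-1,3-dien-5-one | C/C1=C\C=C(\C(C)C)C(=O)C[C@@](C)(O[Si](CC)(CC)CC)CCC1 | intermediate
27 | (1E,3Z,7S)-7-hydroxy-4-isopropyl-1,7-dimethylcyclodeca-1,3-dien-5-one | C/C1=C\C=C(\C(C)C)C(=O)C[C@@](C)(O)CCC1 | intermediate
28 | C7 diethylboron alkoxide chelated to the C5 carbonyl, dative bond not drawn (not isolated) | C/C1=C\C=C(\C(C)C)C(=O)C[C@@](C)(OB(CC)CC)CCC1 | intermediate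
29 | (1E,3Z,5S,7S)-4-isopropyl-1,7-dimethylcyclodeca-1,3-diene-5,7-diol | C/C1=C\C=C(\C(C)C)[C@@H](O)C[C@@](C)(O)CCC1 | intermediate
30 | (1E,3Z,5S,7S)-7-hydroxy-4-isopropyl-1,7-dimethylcyclodeca-1,3-dien-5-yl 4-(tert-butyldimethylsilyloxy)benzoate | C/C1=C\C=C(\C(C)C)[C@@H](OC(=O)c2ccc(O[Si](C)(C)C(C)(C)C)cc2)C[C@@](C)(O)CCC1 | intermediate
31 | (1E,3Z,5S,7S)-7-hydroxy-4-isopropyl-1,7-dimethylcyclodeca-1,3-dien-5-yl 4-hydroxybenzoate | C/C1=C\C=C(\C(C)C)[C@@H](OC(=O)c2ccc(O)cc2)C[C@@](C)(O)CCC1 | target

Total step count: 18.
Longest linear sequence: 15 steps (steps 4 to 18, from 11 to 31).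

**Steps most likely to fail**

**Step 13.**
- What may go wrong: intermolecular alkylation may outrun the slow attack of the crowded, fully substituted carbanion. O-allylation may persist. The alkene geometry may erode through syn/anti exchange in the allyl complex.
- Fallback, a metal-free macro-alkylation: it sets out from 23. K2CO3 in MeOH at 0 °C, followed by a mildly acidic work-up, removes the carbonate by transesterification and gives the allylic alcohol keto sulfone F1. An Appel reaction (CBr4, PPh3, CH2Cl2, 0 °C) converts it under neutral conditions into the E allylic bromide keto sulfone F2. Slow addition of F2 to Cs2CO3 in DMF at high dilution closes C3–C4 by direct SN2 displacement. No allyl-metal species can scramble the geometry in this closure. The fallback returns to the route at 25.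

**Step 14.**
- What may go wrong: enolisation at C6 may compete and lead to loss of the C7 silyloxy group. Elimination may go toward the isopropyl methine, or the new double bond may form with incomplete geometric control.
- Fallback, a base-free dehydrogenation by way of selenium: it sets out from 25. SmI2 (2.2 equiv, THF, −78 °C) cleaves the C4–S bond reductively and gives the C4=C5 samarium enolate F3 regiospecifically. PhSeBr added to the same flask gives the C4 phenylselanyl ketone F4. H2O2 with pyridine in CH2Cl2 at 0 °C oxidises it to the selenoxide F5. This should undergo syn elimination toward the allylic C3 hydrogen below room temperature, returning to the route at 26.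

**Step 16.**
- What may go wrong: chelate formation at the tertiary hydroxyl may be slow. Facial selectivity may be poor, because the axial C7 methyl group hinders the axial approach of hydride.
- Fallback, reagent control in place of chelation control: it sets out from 26. Corey–Bakshi–Shibata reduction uses (R)-1-methyl-3,3-diphenyltetrahydro-1H,3H-pyrrolo[1,2-c][1,3,2]oxazaborole and BH3·SMe2 in toluene at −40 °C, with the alkenyl side acting as the large group. It should give the 5S allylic alcohol silyl ether F6. Steglich esterification with 10 gives the bis-silylated ester F7. HF·pyridine in THF removes both silyl groups at once and the fallback rejoins the route at 31.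

**Further compounds**

F1 | step 13 | (2E,7S)-1-hydroxy-3,7,11-trimethyl-10-(phenylsulfonyl)-7-(triethylsilyloxy)dodec-2-en-9-one | CC(C)C(C(=O)C[C@@](C)(O[Si](CC)(CC)CC)CCC/C(C)=C/CO)S(=O)(=O)c1ccccc1
F2 | step 13 | (2E,7S)-1-bromo-3,7,11-trimethyl-10-(phenylsulfonyl)-7-(triethylsilyloxy)dodec-2-en-9-one | CC(C)C(C(=O)C[C@@](C)(O[Si](CC)(CC)CC)CCC/C(C)=C/CBr)S(=O)(=O)c1ccccc1
F3 | step 14 | C4=C5 samarium enolate of the desulfonylated ten-membered ketone, drawn as ions | C/C1=C\CC(C(C)C)=C([O-])C[C@@](C)(O[Si](CC)(CC)CC)CCC1.[Sm+3].[I-].[I-]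
F4 | step 14 | (1E,7S)-4-isopropyl-1,7-dimethyl-4-(phenylselanyl)-7-(triethylsilyloxy)cyclodec-1-en-5-one | C/C1=C\CC(C(C)C)([Se]c2ccccc2)C(=O)C[C@@](C)(O[Si](CC)(CC)CC)CCC1
F5 | step 14 | selenoxide of F4 | C/C1=C\CC(C(C)C)([Se](=O)c2ccccc2)C(=O)C[C@@](C)(O[Si](CC)(CC)CC)CCC1
F6 | step 16 | (1E,3Z,5S,7S)-4-isopropyl-1,7-dimethyl-7-(triethylsilyloxy)cyclodeca-1,3-dien-5-ol | C/C1=C\C=C(\C(C)C)[C@@H](O)C[C@@](C)(O[Si](CC)(CC)CC)CCC1
F7 | step 16 | (1E,3Z,5S,7S)-4-isopropyl-1,7-dimethyl-7-(triethylsilyloxy)cyclodeca-1,3-dien-5-yl 4-(tert-butyldimethylsilyloxy)benzoate | C/C1=C\C=C(\C(C)C)[C@@H](OC(=O)c2ccc(O[Si](C)(C)C(C)(C)C)cc2)C[C@@](C)(O[Si](CC)(CC)CC)CCC1
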